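## Analysis of the target

The target 18 is a depside: two benzene rings, each carrying six substituents, joined only by an ester between the carbonyl carbon on C1' of ring A and the phenolic oxygen on C4 of ring B. Ring B is numbered from the carbon bearing the methyl ester (C1 CO2Me, C2 OMe, C3 Me, C4 O-acyl, C5 Me, C6 Me) and ring A from the carbon bearing the depside carbonyl (C1', then C2' Me, C3' Cl, C4' OH, C5' Me, C6' OH). There is no stereocentre, so the problem is one of regiochemistry and crowding. The sensitive points are the aryl ester, which is an activated acyl donor and is split by alkoxides, amines and hydroxide; the free resorcinol of ring A, which is easily over-halogenated or oxidized; and the aryl chloride, which limits reductive conditions late in the route. The difficulty lies in placing twelve substituents without ambiguity, in keeping three oxygen states apart (two free phenols on ring A, a methyl ether and an acylated oxygen on ring B), and above all in the ester, which sits between four ortho substituents (C2' methyl and C6' hydroxyl on one side, C3 and C5 methyls on the other). The plan rests on the fact that C3'(Cl)–C4'(OH)–C5'(Me)–C6'(OH) is the carbon chain of a 4-chloro-2-methylacetoacetate in its doubly enolized form, while C1'(carbonyl)–C2'(Me) is the triple bond of a but-2-ynoate. That but-2-ynoate can already be the ester of ring B, so the crowded ester is made while its acyl part is still a slim, linear alkyne, and ring A with its chlorine is grown onto it afterwards.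

## Retrosynthetic reasoning

**Ring A (18 ⇒ 17 ⇒ 8 + 16).** The bonds C2'–C3' and C1'–C6' are cut. Adding back the methoxy group and the two silyl groups that leave on aromatization turns 18 into the cyclohexa-1,4-diene 17, which is the [4+2] adduct of the chloro diene 16 and the aryl ynoate 8. This cut is preferred to the ester C–O bond, because that one would require acylating a phenol between two ortho methyls with an aroyl donor that is itself doubly ortho-substituted and carries free hydroxyls. The gain is that ring A, the position of chlorine and both free phenols all come from one step, with no protecting group on ring A. The forward reaction has to join the CHCl terminus of 16 to the β carbon of 8 and then aromatize without losing chlorine.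

**Diene (16 ⇒ 14 ⇒ 13).** The two O–Si bonds are cut in turn. 16 is the doubly silylated bis-enol of the chloro keto ester 13, reached through the mono-silyl enol ether 14 and its γ-deprotonation. The forward steps have to form the ketene silyl acetal without touching the C–Cl bond.

**Keto ester (13 ⇒ 9 + 10).** The C2–C3 bond of 13 is cut between the propanoate α carbon and the chloroacetyl carbonyl. This puts the methyl at C2 and the chlorine at C4 from the start and avoids regioselective alkylation or halogenation of an acetoacetate. The forward acylation must stop at the ketone stage, which is why the acyl donor 10 is an N-methoxy-N-methylamide.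

**Ynoate ester (8 ⇒ 6 + 7).** The ester C–O bond is cut at the stage where the acyl partner 7 is small and linear. The forward step is an ordinary carbodiimide esterification of the hindered phenol 6.

**C5 methyl of ring B (6 ⇒ 5 ⇒ 4 ⇒ 3).** The C5–CH3 bond is traced back to a C5–Br bond, and the free C4 hydroxyl to its benzyl ether. C5 is the only unsubstituted position of 3, so electrophilic bromination is unambiguous, and a palladium-catalysed methylation replaces bromine. The benzyl group is removed last so that only the C4 oxygen is free for acylation.

**Oxygen differentiation (3 ⇒ 2 ⇒ 1).** The O–CH3 bond at C2 and the O–benzyl bond at C4 are cut. In 1 the C2 hydroxyl is hydrogen-bonded to the ester and the C4 hydroxyl is not, so the order benzylation, then methylation, distinguishes them. 1 is a commercial resorcylate that already has five of the six ring B substituents in place.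

## Alternatives that were turned down

**Alternative 1:** Ring B is taken apart at C5–C6 and C2–C3, which leads to pentan-3-one A2 and dimethyl 2-(1-methoxyethylidene)malonate A3.
- Forward step: the enolate of A2 would replace the methoxy group of A3 by addition–elimination (C5–C6). The second α carbon of the ketone would then attack one of the two ester groups (C2–C3), and enolization would give methyl 2,4-dihydroxy-3,5,6-trimethylbenzoate A1.
- For it: one flask, commodity reagents, and all six ring B substituents placed at once, with the symmetry of A2 removing any regiochemical question. On the step count to the ring B carbon skeleton it is stronger than the chosen route, which spends steps 3 and 4 on the C5 methyl alone.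
- Against it: the first bond must form at a fully substituted β carbon that is deactivated by its methoxy donor. The ketone must then be enolized on its other side while the more acidic vinylogous malonate position of the first adduct is present. The enol oxygen can also close onto the ester in place of carbon, which would end in a 2-pyranone.
- Comparison: A1 has both phenols free, so the benzylation, methylation and hydrogenolysis of steps 1, 2 and 5 are still needed to reach 6, and ring A, the chlorine and the crowded ester are not addressed. The chosen route accepts one more routine step on ring B, starting from 1, and keeps its single uncertain step for the half of the molecule that is hard.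

**Alternative 2:** Ring B is taken apart at C1–C6, C1–C2, C3–C4 and C4–C5, which leads to methyl (E)-2-diazo-4-methyl-3-oxohex-4-enoate A5 and 1-methoxyprop-1-yne A6.
- Forward step: photolysis of A5 would cause a Wolff rearrangement in which the alkenyl group moves to the carbene carbon (C1–C6). The ester-substituted vinylketene would add A6 by [2+2] (C3–C4 and C1–C2). The 4-alkenylcyclobutenone would open to a dienylketene and close by 6π electrocyclization (C4–C5), giving after tautomerization methyl 4-hydroxy-2-methoxy-3,5,6-trimethylbenzoate A4, which is the same compound as 6.
- For it: A4 arrives with the C2 methyl ether and the free C4 hydroxyl already distinguished, with no protecting group and in about three steps. On ring B this is stronger than steps 1 to 5 of the chosen route.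
- Against it: the ketene carbon carries an ester, and such acyl-type ketenes can add an ynol ether across the carbonyl–ketene unit to give a pyranone in place of the cyclobutenone. The electrocyclization has to close a ring in which every carbon is substituted. A5 needs a diazo transfer, A6 is volatile and not a shelf reagent, and the photochemical step is awkward to scale.
- Comparison: like alternative 1 it solves only ring B, which is not where the difficulty lies. The chosen route reaches 6 by conventional operations and in exchange builds ring A, the chlorine position and both free phenols directly on the preformed ester.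

**Alternative 3:** Ring A is cut at C1'–C2' only, which leads to the ring B aryl ester A7 of a 4-methyl-3,5,7-trioxooctanoyl chain.
- Forward step: an intramolecular aldol of chain C2 onto the C7 ketone, dehydration and enolization would give the dechloro depside A8. A8 would then be chlorinated at C3', its only free ring position.
- For it: the folding follows the biosynthetic pattern and needs no sensitive diene. The late chlorination is regiochemically unambiguous, and on that point it is as strong as the chosen route.
- Against it: A7 combines three enolizable ketones with an activated aryl ester. The C5 enol oxygen can lactonize onto the ester carbonyl, and the C6 carbon can attack it in a Claisen mode. Both paths expel ring B as A4 and destroy the depside bond. Assembling the triketo chain by polyanion chemistry is hard to reconcile with an aryl ester, and the sequence is longer by the chain construction and the chlorination.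
- Comparison: the chosen route forms the same ring from an alkyne and a neutral silyl diene, so no free enolate sits within reach of the aryl ester, and chlorine is placed by construction.

Key step: step 10

Remark: 18 has no stereocentre; 13 and the non-isolated 12 and 17 are racemic, and the double-bond geometries of 11, 14 and the C1=C2 bond of 16 do not affect the product.

## Route

**Step 1**
Reactants: 1 methyl 2,4-dihydroxy-3,6-dimethylbenzoate
Product: 2 methyl 4-(benzyloxy)-2-hydroxy-3,6-dimethylbenzoate
Conditions: BnBr (1.05 equiv), K2CO3, acetone, reflux
Reagents that add atoms: benzyl bromide, BrCc1ccccc1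
Why: Williamson ether synthesis; the C2 hydroxyl is held in a hydrogen bond to the ester carbonyl and is flanked by the ester and the C3 methyl, so the freer C4 phenoxide should be alkylated selectively by one equivalent of halide.

**Step 2**
Reactants: 2 methyl 4-(benzyloxy)-2-hydroxy-3,6-dimethylbenzoate
Product: 3 methyl 4-(benzyloxy)-2-methoxy-3,6-dimethylbenzoate
Conditions: MeI (excess), K2CO3, DMF, 50 °C
Reagents that add atoms: iodomethane, CI
Why: Williamson O-methylation; with the C4 oxygen blocked, the chelated C2 phenol is the only acidic site and should be methylated in a polar aprotic solvent, the doubly ortho-substituted methyl ester being inert to carbonate.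

**Step 3**
Reactants: 3 methyl 4-(benzyloxy)-2-methoxy-3,6-dimethylbenzoate
Product: 4 methyl 4-(benzyloxy)-5-bromo-2-methoxy-3,6-dimethylbenzoate
Conditions: NBS, MeCN, rt, dark
Reagents that add atoms: N-bromosuccinimide, O=C1CCC(=O)N1Br
Why: Electrophilic aromatic bromination; C5 is the only unsubstituted position of the electron-rich ring, ortho to the benzyloxy group, para to the methoxy group and meta to the ester, and polar conditions without light or initiator keep the reaction away from the benzylic positions.

**Step 4**
Reactants: 4 methyl 4-(benzyloxy)-5-bromo-2-methoxy-3,6-dimethylbenzoate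
Product: 5 methyl 4-(benzyloxy)-2-methoxy-3,5,6-trimethylbenzoate
Conditions: trimethylboroxine, Pd(OAc)2 (cat.), SPhos (cat.), K3PO4, toluene/H2O, 100 °C
Reagents that add atoms: trimethylboroxine, CB1OB(C)OB(C)O1
Why: Suzuki–Miyaura methylation; the bulky, electron-rich biaryl phosphine lets zerovalent palladium insert into an electron-rich bromide with two ortho substituents, and the hindered methyl ester and the benzyl ether should be stable to phosphate base.

**Step 5**
Reactants: 5 methyl 4-(benzyloxy)-2-methoxy-3,5,6-trimethylbenzoate
Product: 6 methyl 4-hydroxy-2-methoxy-3,5,6-trimethylbenzoate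
Conditions: H2 (1 atm), 10% Pd/C, EtOAc, rt
Reagents that add atoms: none
Why: Hydrogenolysis of the benzyl ether; no other group in 5 is reducible under these conditions, and the step frees exactly the C4 oxygen that is to be acylated.

**Step 6**
Reactants: 6 methyl 4-hydroxy-2-methoxy-3,5,6-trimethylbenzoate; 7 but-2-ynoic acid
Product: 8 3-methoxy-4-(methoxycarbonyl)-2,5,6-trimethylphenyl but-2-ynoate
Conditions: DCC, DMAP (0.1 equiv), CH2Cl2, 0 °C → rt
Reagents that add atoms: none
Why: Steglich esterification; the acyl group is linear at the alkyne and can reach the oxygen between the two ortho methyls, and low temperature with only catalytic DMAP limits conjugate addition to the activated ynoate.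

**Step 7**
Reactants: 9 methyl propanoate; 10 2-chloro-N-methoxy-N-methylacetamide
Product: 13 methyl 4-chloro-2-methyl-3-oxobutanoate (racemic), via lithium enolate 11 (not isolated), via lithium alkoxide adduct 12 (not isolated)
Conditions: LiN(iPr)2, THF, −78 °C; then 10 (to a slight excess of 11), −78 → −40 °C; 1 M HCl
Reagents that add atoms: none
Why: Crossed Claisen-type acylation of an ester enolate by an N-methoxy-N-methylamide; the lithium-chelated adduct 12 does not collapse before the quench, so the acidic keto ester 13 never meets the enolate, and at low temperature addition to the carbonyl should outrun displacement of chloride.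

**Step 8**
Reactants: 13 methyl 4-chloro-2-methyl-3-oxobutanoate
Product: 14 methyl (E)-4-chloro-2-methyl-3-(trimethylsilyloxy)but-2-enoate
Conditions: Me3SiCl, Et3N, toluene, rt; filtration, distillation
Reagents that add atoms: chlorotrimethylsilane, C[Si](C)(C)Cl
Why: O-silylation of the enol form of a β-keto ester under soft enolization; the product masks the chloro ketone, and its double-bond geometry (E expected, a mixture tolerated) is of no consequence because this bond becomes the central single bond of the diene.

**Step 9**
Reactants: 14 methyl (E)-4-chloro-2-methyl-3-(trimethylsilyloxy)but-2-enoate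
Product: 16 (1Z,3Z)-4-chloro-1-methoxy-2-methyl-1,3-bis(trimethylsilyloxy)buta-1,3-diene, via lithium dienolate 15 (not isolated)
Conditions: LiN(iPr)2, THF, −78 °C; Me3SiCl, −78 °C → rt; pentane, filtration under Ar; used crude
Reagents that add atoms: chlorotrimethylsilane, C[Si](C)(C)Cl
Why: γ-Deprotonation of the silyloxy enoate to the vinylogous ester enolate and O-silylation at the hard oxygen terminus, the standard route to 1-alkoxy-1,3-bis(silyloxy)buta-1,3-dienes; chlorine acidifies the γ hydrogens and should take the position cis to the C3 silyloxy group (3Z), away from the C2 methyl, which is the geometry that can reach the s-cis conformation.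

**Step 10**
Reactants: 16 (1Z,3Z)-4-chloro-1-methoxy-2-methyl-1,3-bis(trimethylsilyloxy)buta-1,3-diene; 8 3-methoxy-4-(methoxycarbonyl)-2,5,6-trimethylphenyl but-2-ynoate
Product: 18 3-methoxy-4-(methoxycarbonyl)-2,5,6-trimethylphenyl 3-chloro-4,6-dihydroxy-2,5-dimethylbenzoate (the target), via cycloadduct 17 (not isolated)
Conditions: 16 (3 equiv), toluene, 120 °C, sealed tube; then 1 M HCl, THF, 0 °C → rt
Reagents that add atoms: none
Why: The step is a normal-electron-demand [4+2] cycloaddition, expected to be concerted but asynchronous, in which the bond from the CHCl terminus of 16 (future C3') to the β carbon of the ynoate (future C2') is the more advanced and the bond from the ketene acetal carbon (future C6') to the α carbon (future C1') completes the ring. Ring A is closed by the intermolecular cycloaddition itself, suprafacial on both partners, so no separate cyclization with its own ring-size preference is involved. The closest known reaction type is the addition of 1-alkoxy-1,3-bis(silyloxy)buta-1,3-dienes to acetylenic esters followed by aromatization to resorcylates. The step needs regioselectivity, and polarization secures it: the CHCl carbon is the enol ether β carbon of the C3 silyloxy group and the vinylogous terminus of the ketene acetal and so has the largest HOMO coefficient, the β carbon of 8 has the largest LUMO coefficient, and this puts chlorine next to the C2' methyl and the C6' oxygen next to the carbonyl-bearing carbon. The adduct 17 has two stereocentres, C3' and C6' (Cl and OMe cis, fixed by the diene geometry), but both become sp2 on aromatization, so no stereocontrol is needed and a geometric mixture at C1=C2 of 16 would converge. Acid then hydrolyses the silyl methyl ketal at C6' to the ketone with loss of methanol, the resulting 4-chlorocyclohexa-2,5-dienone tautomerizes by loss of the C3' hydrogen, and the remaining silyl ether is cleaved. Chlorine should be kept because no ring carbon next to C3' carries a hydrogen, so hydrogen chloride cannot be eliminated, and loss of the C3' proton is far faster than loss of chlorine as a cation; the ester, shielded by four ortho groups, should survive dilute aqueous acid. The aryl ester makes the alkyne more electron-poor than an alkyl ynoate would, and the linear alkyne keeps the crowded termini apart until bonding, which is the reason for making the ester before the ring.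

## Compound list

1 | methyl 2,4-dihydroxy-3,6-dimethylbenzoate | COC(=O)c1c(C)cc(O)c(C)c1O | starting material
2 | methyl 4-(benzyloxy)-2-hydroxy-3,6-dimethylbenzoate | COC(=O)c1c(C)cc(OCc2ccccc2)c(C)c1O | intermediate
3 | methyl 4-(benzyloxy)-2-methoxy-3,6-dimethylbenzoate | COC(=O)c1c(C)cc(OCc2ccccc2)c(C)c1OC | intermediate
4 | methyl 4-(benzyloxy)-5-bromo-2-methoxy-3,6-dimethylbenzoate | COC(=O)c1c(C)c(Br)c(OCc2ccccc2)c(C)c1OC | intermediate
5 | methyl 4-(benzyloxy)-2-methoxy-3,5,6-trimethylbenzoate | COC(=O)c1c(C)c(C)c(OCc2ccccc2)c(C)c1OC | intermediate
6 | methyl 4-hydroxy-2-methoxy-3,5,6-trimethylbenzoate (ring B phenol) | COC(=O)c1c(C)c(C)c(O)c(C)c1OC | intermediate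
7 | but-2-ynoic acid | CC#CC(=O)O | starting material
8 | 3-methoxy-4-(methoxycarbonyl)-2,5,6-trimethylphenyl but-2-ynoate | COC(=O)c1c(C)c(C)c(OC(=O)C#CC)c(C)c1OC | intermediate
9 | methyl propanoate | CCC(=O)OC | starting material
10 | 2-chloro-N-methoxy-N-methylacetamide | CON(C)C(=O)CCl | starting material
11 | lithium 1-methoxyprop-1-en-1-olate (lithium enolate of 9; methyl cis to methoxy, geometry without consequence) | C/C=C(\OC)O[Li] | intermediate (not isolated)
12 | methyl 4-chloro-3-(lithiooxy)-3-[methoxy(methyl)amino]-2-methylbutanoate (racemic diastereomer mixture) | COC(=O)C(C)C(CCl)(O[Li])N(C)OC | intermediate (not isolated)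
13 | methyl 4-chloro-2-methyl-3-oxobutanoate (racemic) | COC(=O)C(C)C(=O)CCl | intermediate
14 | methyl (E)-4-chloro-2-methyl-3-(trimethylsilyloxy)but-2-enoate | COC(=O)/C(C)=C(\CCl)O[Si](C)(C)C | intermediate
15 | lithium 4-chloro-1-methoxy-2-methyl-3-(trimethylsilyloxy)buta-1,3-dien-1-olate (chlorine cis to the C3 silyloxy group) | CO/C(O[Li])=C(C)/C(O[Si](C)(C)C)=C/Cl | intermediate (not isolated)
16 | (1Z,3Z)-4-chloro-1-methoxy-2-methyl-1,3-bis(trimethylsilyloxy)buta-1,3-diene | CO/C(O[Si](C)(C)C)=C(C)/C(O[Si](C)(C)C)=C/Cl | intermediate
17 | 3-methoxy-4-(methoxycarbonyl)-2,5,6-trimethylphenyl 3-chloro-6-methoxy-2,5-dimethyl-4,6-bis(trimethylsilyloxy)cyclohexa-1,4-diene-1-carboxylate (racemic, Cl and OMe cis; one enantiomer drawn) | COC(=O)c1c(C)c(C)c(OC(=O)C2=C(C)[C@@H](Cl)C(O[Si](C)(C)C)=C(C)[C@]2(OC)O[Si](C)(C)C)c(C)c1OC | intermediate (not isolated)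
18 | 3-methoxy-4-(methoxycarbonyl)-2,5,6-trimethylphenyl 3-chloro-4,6-dihydroxy-2,5-dimethylbenzoate | COC(=O)c1c(C)c(C)c(OC(=O)c2c(C)c(Cl)c(O)c(C)c2O)c(C)c1OC | target

## Step count and least certain steps

Total step count: 10. Longest linear sequence: 7 steps (steps 1 to 6, then step 10); the diene branch (steps 7 to 9) joins at step 10.

**Step 10 (key step).**
- Risk: both bond-forming termini of each partner are fully substituted, so cycloaddition may be slow enough that thermal desilylation or silyl migration of 16 outpaces bond formation. Ionization of the C6' ketal with loss of the silyloxy group in place of the methoxy group would leave a methyl ether at C6'.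
- Fallback (sets out from 1 and 6, returns at 18): the crowded ester is made conventionally from a finished ring A acid.
  - Chlorination of 1 at its only free ring position (SO2Cl2, Et2O, 0 °C) should give methyl 3-chloro-4,6-dihydroxy-2,5-dimethylbenzoate F1.
  - Benzylation of both hydroxyls (BnBr, K2CO3, DMF, 80 °C) should give methyl 2,4-bis(benzyloxy)-5-chloro-3,6-dimethylbenzoate F2.
  - Cleavage of the hindered methyl ester (KOH, DMSO/H2O, 100 °C) should give 2,4-bis(benzyloxy)-5-chloro-3,6-dimethylbenzoic acid F3.
  - Activation of F3 as its mixed trifluoroacetic anhydride ((CF3CO)2O, toluene, rt) in the presence of 6 should give the protected depside 3-methoxy-4-(methoxycarbonyl)-2,5,6-trimethylphenyl 2,4-bis(benzyloxy)-5-chloro-3,6-dimethylbenzoate F4.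
  - Brief hydrogenolysis (H2, 10% Pd/C, EtOAc, rt, stopped at full debenzylation to spare the aryl chloride) should give 18.

**Step 9.**
- Risk: deprotonation at a carbon that carries chlorine may be accompanied by loss of chloride, self-condensation or C-silylation, and the diene may hydrolyse during isolation, so that material of insufficient quality reaches the key step.
- Fallback (sets out from 8, returns at 18): chlorine is introduced last, from commercial methyl 2-methyl-3-oxobutanoate as the four-carbon source.
  - Me3SiCl, Et3N should give methyl (E)-2-methyl-3-(trimethylsilyloxy)but-2-enoate F5.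
  - LiN(iPr)2, then Me3SiCl should give the robust chlorine-free diene (Z)-1-methoxy-2-methyl-1,3-bis(trimethylsilyloxy)buta-1,3-diene F6.
  - Cycloaddition of F6 with 8 (toluene, 120 °C) should give the adduct 3-methoxy-4-(methoxycarbonyl)-2,5,6-trimethylphenyl 6-methoxy-2,5-dimethyl-4,6-bis(trimethylsilyloxy)cyclohexa-1,4-diene-1-carboxylate F7.
  - Acidic work-up (1 M HCl, THF) should give the dechloro depside 3-methoxy-4-(methoxycarbonyl)-2,5,6-trimethylphenyl 2,4-dihydroxy-3,6-dimethylbenzoate F8, identical with A8.
  - Chlorination with one equivalent of SO2Cl2 (Et2O, 0 °C) at C3', the only free ring position, should give 18.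

**Step 7.**
- Risk: proton transfer from the acidic CH2Cl group of 10 to the enolate, or attack of the enolate at the carbon bearing chlorine, may compete with addition to the amide carbonyl.
- Fallback (sets out from 9, returns at 13): the basic enolate is replaced by a neutral nucleophile.
  - 9 is converted (LiN(iPr)2, Me3SiCl, THF, −78 °C) into the ketene silyl acetal (E)-1-methoxy-1-(trimethylsilyloxy)prop-1-ene F9.
  - C-acylation of F9 with chloroacetyl chloride (CH2Cl2, ZnCl2 cat., 0 °C → rt), followed by aqueous work-up, should give 13.

**Step 6.**
- Risk: acylation of the doubly ortho-substituted phenol may be slow enough for the activated acid to rearrange to its N-acylurea, or for DMAP to add to the β carbon of the activated ynoate.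
- Fallback (sets out from 6, returns at 8): the triple bond is made after the ester.
  - Acetoacetylation of 6 by the acylketene released from 2,2,6-trimethyl-4H-1,3-dioxin-4-one (xylene, 130 °C) should give 3-methoxy-4-(methoxycarbonyl)-2,5,6-trimethylphenyl 3-oxobutanoate F10.
  - Triflation of its chelated sodium enolate (NaH, (CF3SO2)2O, Et2O, 0 °C) should give the enol triflate 3-methoxy-4-(methoxycarbonyl)-2,5,6-trimethylphenyl (Z)-3-[(trifluoromethylsulfonyl)oxy]but-2-enoate F11.
  - Anti elimination with a hindered base (LiN(SiMe3)2, THF, −78 °C) should give 8.

## Further compounds

F1 | step 10 | methyl 3-chloro-4,6-dihydroxy-2,5-dimethylbenzoate | COC(=O)c1c(C)c(Cl)c(O)c(C)c1O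
F2 | step 10 | methyl 2,4-bis(benzyloxy)-5-chloro-3,6-dimethylbenzoate | COC(=O)c1c(C)c(Cl)c(OCc2ccccc2)c(C)c1OCc1ccccc1
F3 | step 10 | 2,4-bis(benzyloxy)-5-chloro-3,6-dimethylbenzoic acid | OC(=O)c1c(C)c(Cl)c(OCc2ccccc2)c(C)c1OCc1ccccc1
F4 | step 10 | 3-methoxy-4-(methoxycarbonyl)-2,5,6-trimethylphenyl 2,4-bis(benzyloxy)-5-chloro-3,6-dimethylbenzoate | COC(=O)c1c(C)c(C)c(OC(=O)c2c(C)c(Cl)c(OCc3ccccc3)c(C)c2OCc2ccccc2)c(C)c1OC
F5 | step 9 | methyl (E)-2-methyl-3-(trimethylsilyloxy)but-2-enoate | COC(=O)/C(C)=C(\C)O[Si](C)(C)C
F6 | step 9 | (Z)-1-methoxy-2-methyl-1,3-bis(trimethylsilyloxy)buta-1,3-diene | CO/C(O[Si](C)(C)C)=C(C)/C(O[Si](C)(C)C)=C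
F7 | step 9 | 3-methoxy-4-(methoxycarbonyl)-2,5,6-trimethylphenyl 6-methoxy-2,5-dimethyl-4,6-bis(trimethylsilyloxy)cyclohexa-1,4-diene-1-carboxylate (racemic) | COC(=O)c1c(C)c(C)c(OC(=O)C2=C(C)CC(O[Si](C)(C)C)=C(C)C2(OC)O[Si](C)(C)C)c(C)c1OC
F8 | step 9 | 3-methoxy-4-(methoxycarbonyl)-2,5,6-trimethylphenyl 2,4-dihydroxy-3,6-dimethylbenzoate | COC(=O)c1c(C)c(C)c(OC(=O)c2c(C)cc(O)c(C)c2O)c(C)c1OC
F9 | step 7 | (E)-1-methoxy-1-(trimethylsilyloxy)prop-1-ene | C/C=C(\OC)O[Si](C)(C)C
F10 | step 6 | 3-methoxy-4-(methoxycarbonyl)-2,5,6-trimethylphenyl 3-oxobutanoate | COC(=O)c1c(C)c(C)c(OC(=O)CC(C)=O)c(C)c1OC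
F11 | step 6 | 3-methoxy-4-(methoxycarbonyl)-2,5,6-trimethylphenyl (Z)-3-[(trifluoromethylsulfonyl)oxy]but-2-enoate | COC(=O)c1c(C)c(C)c(OC(=O)/C=C(/C)OS(=O)(=O)C(F)(F)F)c(C)c1OC
A1 | alternative 1 | methyl 2,4-dihydroxy-3,5,6-trimethylbenzoate | COC(=O)c1c(C)c(C)c(O)c(C)c1O
A2 | alternative 1 | pentan-3-one | CCC(=O)CC
A3 | alternative 1 | dimethyl 2-(1-methoxyethylidene)malonate | COC(C)=C(C(=O)OC)C(=O)OC
A4 | alternative 2 | methyl 4-hydroxy-2-methoxy-3,5,6-trimethylbenzoate | COC(=O)c1c(C)c(C)c(O)c(C)c1OC
A5 | alternative 2 | methyl (E)-2-diazo-4-methyl-3-oxohex-4-enoate | COC(=O)C(=[N+]=[N-])C(=O)/C(C)=C/C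
A6 | alternative 2 | 1-methoxyprop-1-yne | COC#CC
A7 | alternative 3 | 3-methoxy-4-(methoxycarbonyl)-2,5,6-trimethylphenyl 4-methyl-3,5,7-trioxooctanoate (racemic) | COC(=O)c1c(C)c(C)c(OC(=O)CC(=O)C(C)C(=O)CC(C)=O)c(C)c1OC
A8 | alternative 3 | 3-methoxy-4-(methoxycarbonyl)-2,5,6-trimethylphenyl 2,4-dihydroxy-3,6-dimethylbenzoate | COC(=O)c1c(C)c(C)c(OC(=O)c2c(C)cc(O)c(C)c2O)c(C)c1OC
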